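**Plan**
- Numbering of the target (bicyclo[3.2.1]oct-3-ene-2,8-dione): C2=O, C3=C4 (styryl on C4), bridgeheads C1 and C5, C6 (3,5-dihydroxyphenyl), C7 (3,4-dihydroxyphenyl), C8=O.
- Retrosynthesis: the six O-benzyl groups come off first; C4–C5 and C3=C4 are cut by a retro-aldol to a 1,3,5-triketone; C3–C4 is cut (Claisen) to a 2-acetylcyclopentanone and a cinnamoyl unit; C6–C7 is cut last.
- Enabling feature: the C8 carbonyl sits between C1 and C5, and both aryl-bearing carbons C6 and C7 are β to it. Ring C1–C8–C5–C6–C7 is therefore the product of a 4π-conrotatory closure of a cross-conjugated 1,5-diaryl dienone, and the trans aryl groups are what conrotation of an E,E-dienone gives.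
- Forward: acetylacetone and two aldehydes give the 2-acetyl dienone (2 steps); an asymmetric reductive Nazarov closure makes the cyclopentanone (C6–C7); dianion acylation adds C4 with its styryl group; a triketone aldol condensation closes the six-membered ring and the bicycle; debenzylation. The acetyl group serves as chelating group in the key step and stays as C2–C3.
- Stereochemistry: C6 and C7 (trans and absolute) come from ligand-controlled conrotation in the key step; C1 and C5 are relayed in the aldol closure (cis bridging is forced, C5 reacts anti to the C6 aryl, C1 epimerises through its enol).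

Key step: step 3

Assumption: in 8 and 11 the carbon between the two carbonyl groups (C2 of the cyclopentanone) is configurationally labile through its enol; both are drawn as the diketo tautomer with the acyl group trans to the neighbouring aryl, and only C3 and C4 are fixed before step 6. Compound 5 is expected as an E/Z mixture at the benzylidene and is drawn as the isomer that cyclises.

Step 1
Reactants: 1 3,5-bis(benzyloxy)benzaldehyde; 2 pentane-2,4-dione (3 equiv)
Product: 3 (5E)-6-[3,5-bis(benzyloxy)phenyl]hex-5-ene-2,4-dione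
Conditions: B2O3, B(OnBu)3, nBuNH2 (cat.), EtOAc, 70 °C; then 1 M HCl, 60 °C
Reagents that add atoms: none
Why: boron-templated aldol condensation, in which the boron chelate of 2 masks C3 and activates the methyl groups, excess 2 should hold the reaction at the mono-adduct, and E1cB dehydration gives the E-styryl ketone.

Step 2
Reactants: 3 (5E)-6-[3,5-bis(benzyloxy)phenyl]hex-5-ene-2,4-dione; 4 3,4-bis(benzyloxy)benzaldehyde
Product: 5 (3E,5E)-3-{[3,4-bis(benzyloxy)phenyl]methylidene}-6-[3,5-bis(benzyloxy)phenyl]hex-5-ene-2,4-dione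
Conditions: piperidine (cat.), AcOH (cat.), PhMe, reflux, Dean–Stark
Reagents that add atoms: none
Why: Knoevenagel condensation at the doubly activated C3 methylene with azeotropic removal of water; the benzylidene geometry is not critical because the isomers should interconvert on the Lewis acid in step 3.

Step 3
Reactants: 5 (3E,5E)-3-{[3,4-bis(benzyloxy)phenyl]methylidene}-6-[3,5-bis(benzyloxy)phenyl]hex-5-ene-2,4-dione
Product: 8 (2S,3S,4R)-2-acetyl-3-[3,4-bis(benzyloxy)phenyl]-4-[3,5-bis(benzyloxy)phenyl]cyclopentan-1-one, via oxyallyl cation 6 (not isolated), via triethylsilyl enol ether 7 (not isolated)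
Conditions: Sc(OTf)3 (10 mol %), Ph-pybox (12 mol %; the enantiomer that leads to 8 in the 3S,4R series), Et3SiH (3 equiv), 4 Å MS, CH2Cl2, −20 °C to rt; then 1 M HCl, THF
Reagents that add atoms: none
Why: Proposed new method: the Sc(OTf)3–pybox complex chelates the 2,4-dione of 5, the resulting metal-bound pentadienyl cation undergoes thermal 4π-conrotatory electrocyclisation (Nazarov cyclisation) to oxyallyl cation 6, and Et3SiH transfers hydride to its non-acylated terminus (C5) while the silyl group ends on the diketonate oxygen (7) and is lost on acidic work-up. The closest known reaction types are the catalytic asymmetric Nazarov cyclisation of 2-acyl and 2-alkoxycarbonyl divinyl ketones with chiral divalent copper or trivalent scandium Lewis acids, and the silane-interrupted (reductive) Nazarov cyclisation with BF3·OEt2/Et3SiH. The cyclopentanone ring closes by this electrocyclisation between the two β-carbons, which is the bond joining the two aryl-bearing carbons. C3 and C4 are set together: conrotation of the E,E-dienone places the aryl groups trans, and the sense of rotation (3S,4R) should be dictated by the C2-symmetric ligand on the chelated metal; C2 settles thermodynamically with acetyl trans to the C3 aryl. The step needs hydride capture to outrun proton loss, hydride shift and direct 1,4-reduction of the benzylidene dione. The weak hydride donor Et3SiH should react only with the unstabilised oxyallyl cation, the para-benzyloxy group lowers the electrophilicity of the benzylidene carbon, and the cationic terminus lies next to the carbon carrying the 3,5-dioxygenated aryl, where a hydride shift gains no stabilisation.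

Step 4
Reactants: 4 3,4-bis(benzyloxy)benzaldehyde; 9 diethyl {2-[methoxy(methyl)amino]-2-oxoethyl}phosphonate
Product: 10 (2E)-3-[3,4-bis(benzyloxy)phenyl]-N-methoxy-N-methylprop-2-enamide
Conditions: NaH, THF, 0 °C to rt
Reagents that add atoms: none
Why: Horner–Wadsworth–Emmons olefination with a stabilised phosphonate should give the E-configured Weinreb amide.

Step 5
Reactants: 8 (2S,3S,4R)-2-acetyl-3-[3,4-bis(benzyloxy)phenyl]-4-[3,5-bis(benzyloxy)phenyl]cyclopentan-1-one; 10 (2E)-3-[3,4-bis(benzyloxy)phenyl]-N-methoxy-N-methylprop-2-enamide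
Product: 11 (2R,3S,4R)-3-[3,4-bis(benzyloxy)phenyl]-2-{(4E)-5-[3,4-bis(benzyloxy)phenyl]-3-oxopent-4-enoyl}-4-[3,5-bis(benzyloxy)phenyl]cyclopentan-1-one
Conditions: LiN(iPr)2 (2.3 equiv), THF, −78 to −20 °C; then 10, −78 to 0 °C; aq. NH4Cl
Reagents that add atoms: none
Why: Claisen-type C-acylation of a 1,3-diketone dianion, in which the second deprotonation should occur kinetically at the acetyl methyl, this terminal carbanion adds 1,2 to the Weinreb amide, and the chelated tetrahedral adduct prevents over-reaction; no new stereocentre is formed.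

Step 6
Reactants: 11 (2R,3S,4R)-3-[3,4-bis(benzyloxy)phenyl]-2-{(4E)-5-[3,4-bis(benzyloxy)phenyl]-3-oxopent-4-enoyl}-4-[3,5-bis(benzyloxy)phenyl]cyclopentan-1-one
Product: 13 (1R,5S,6S,7S)-7-[3,4-bis(benzyloxy)phenyl]-6-[3,5-bis(benzyloxy)phenyl]-4-{(E)-2-[3,4-bis(benzyloxy)phenyl]ethenyl}bicyclo[3.2.1]oct-3-ene-2,8-dione, via bridged aldol 12 (not isolated)
Conditions: TsOH·H2O (0.2 equiv), 4 Å MS, PhMe, 80 °C
Reagents that add atoms: none
Why: intramolecular aldol condensation of the 1,3,5-triketone (the polyketide-type closure that would lead to a resorcinol, stopped at the cyclohexenone because both ring-fusion carbons are bridgeheads), in which the ring CH2 enol should add to the distal side-chain carbonyl on the face anti to the adjacent 3,5-bis(benzyloxy)phenyl group after C2 has epimerised through its enol to bring the acyl chain cis, which fixes C1 and C5 and places the 3,4-bis(benzyloxy)phenyl group endo, while dehydration can only run towards C3 (Bredt's rule).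

Step 7
Reactants: 13 (1R,5S,6S,7S)-7-[3,4-bis(benzyloxy)phenyl]-6-[3,5-bis(benzyloxy)phenyl]-4-{(E)-2-[3,4-bis(benzyloxy)phenyl]ethenyl}bicyclo[3.2.1]oct-3-ene-2,8-dione
Product: 14 (1R,5S,6S,7S)-7-(3,4-dihydroxyphenyl)-6-(3,5-dihydroxyphenyl)-4-[(E)-2-(3,4-dihydroxyphenyl)ethenyl]bicyclo[3.2.1]oct-3-ene-2,8-dione
Conditions: BCl3 (9 equiv), C6HMe5 (18 equiv), CH2Cl2, −78 °C; then MeOH
Reagents that add atoms: none
Why: Lewis acid debenzylation with pentamethylbenzene as a non-basic cation scavenger should cleave all six aryl benzyl ethers at low temperature without touching the styryl dienone or the non-enolisable 1,3-dione, and the bridgehead stereocentres cannot epimerise.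

**Compound list**
1 | 3,5-bis(benzyloxy)benzaldehyde | O=Cc1cc(OCc2ccccc2)cc(OCc2ccccc2)c1 | starting material
2 | pentane-2,4-dione (acetylacetone) | CC(=O)CC(C)=O | starting material
3 | (5E)-6-[3,5-bis(benzyloxy)phenyl]hex-5-ene-2,4-dione (drawn as diketone) | CC(=O)CC(=O)/C=C/c1cc(OCc2ccccc2)cc(OCc2ccccc2)c1 | intermediate
4 | 3,4-bis(benzyloxy)benzaldehyde | O=Cc1ccc(OCc2ccccc2)c(OCc2ccccc2)c1 | starting material
5 | (3E,5E)-3-{[3,4-bis(benzyloxy)phenyl]methylidene}-6-[3,5-bis(benzyloxy)phenyl]hex-5-ene-2,4-dione (aryl cis to acetyl at the benzylidene) | CC(=O)/C(C(=O)/C=C/c1cc(OCc2ccccc2)cc(OCc2ccccc2)c1)=C\c1ccc(OCc2ccccc2)c(OCc2ccccc2)c1 | intermediate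
6 | scandium-bound oxyallyl cation, drawn metal-free as the zwitterion 2-acetyl-3-[3,4-bis(benzyloxy)phenyl]-4-[3,5-bis(benzyloxy)phenyl]-1-oxidocyclopent-1-en-5-ylium, aryl carbons configured as in 8 | CC(=O)C1=C([O-])[CH+][C@@H](c2cc(OCc3ccccc3)cc(OCc3ccccc3)c2)[C@@H]1c1ccc(OCc2ccccc2)c(OCc2ccccc2)c1 | intermediate (not isolated)
7 | triethylsilyl enol ether of 8 (silylated at the ring carbonyl oxygen, C1=C2 double bond), aryl carbons configured as in 8 | CC[Si](CC)(CC)OC1=C(C(C)=O)[C@@H](c2ccc(OCc3ccccc3)c(OCc3ccccc3)c2)[C@H](c2cc(OCc3ccccc3)cc(OCc3ccccc3)c2)C1 | intermediate (not isolated)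
8 | (2S,3S,4R)-2-acetyl-3-[3,4-bis(benzyloxy)phenyl]-4-[3,5-bis(benzyloxy)phenyl]cyclopentan-1-one (all-trans, aryl groups trans) | CC(=O)[C@@H]1[C@@H](c2ccc(OCc3ccccc3)c(OCc3ccccc3)c2)[C@H](c2cc(OCc3ccccc3)cc(OCc3ccccc3)c2)CC1=O | intermediate
9 | diethyl {2-[methoxy(methyl)amino]-2-oxoethyl}phosphonate | CCOP(=O)(CC(=O)N(C)OC)OCC | starting material
10 | (2E)-3-[3,4-bis(benzyloxy)phenyl]-N-methoxy-N-methylprop-2-enamide | CON(C)C(=O)/C=C/c1ccc(OCc2ccccc2)c(OCc2ccccc2)c1 | intermediate
11 | (2R,3S,4R)-3-[3,4-bis(benzyloxy)phenyl]-2-{(4E)-5-[3,4-bis(benzyloxy)phenyl]-3-oxopent-4-enoyl}-4-[3,5-bis(benzyloxy)phenyl]cyclopentan-1-one | O=C(/C=C/c1ccc(OCc2ccccc2)c(OCc2ccccc2)c1)CC(=O)[C@@H]1[C@@H](c2ccc(OCc3ccccc3)c(OCc3ccccc3)c2)[C@H](c2cc(OCc3ccccc3)cc(OCc3ccccc3)c2)CC1=O | intermediate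
12 | (1R,5S,6S,7S)-7-[3,4-bis(benzyloxy)phenyl]-6-[3,5-bis(benzyloxy)phenyl]-4-{(E)-2-[3,4-bis(benzyloxy)phenyl]ethenyl}-4-hydroxybicyclo[3.2.1]octane-2,8-dione (either C4 epimer) | O=C1CC(O)(/C=C/c2ccc(OCc3ccccc3)c(OCc3ccccc3)c2)[C@H]2C(=O)[C@@H]1[C@@H](c1ccc(OCc3ccccc3)c(OCc3ccccc3)c1)[C@@H]2c1cc(OCc2ccccc2)cc(OCc2ccccc2)c1 | intermediate (not isolated)
13 | (1R,5S,6S,7S)-7-[3,4-bis(benzyloxy)phenyl]-6-[3,5-bis(benzyloxy)phenyl]-4-{(E)-2-[3,4-bis(benzyloxy)phenyl]ethenyl}bicyclo[3.2.1]oct-3-ene-2,8-dione | O=C1C=C(/C=C/c2ccc(OCc3ccccc3)c(OCc3ccccc3)c2)[C@H]2C(=O)[C@@H]1[C@@H](c1ccc(OCc3ccccc3)c(OCc3ccccc3)c1)[C@@H]2c1cc(OCc2ccccc2)cc(OCc2ccccc2)c1 | intermediate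
14 | (1R,5S,6S,7S)-7-(3,4-dihydroxyphenyl)-6-(3,5-dihydroxyphenyl)-4-[(E)-2-(3,4-dihydroxyphenyl)ethenyl]bicyclo[3.2.1]oct-3-ene-2,8-dione | O=C1C=C(/C=C/c2ccc(O)c(O)c2)[C@H]2C(=O)[C@@H]1[C@@H](c1ccc(O)c(O)c1)[C@@H]2c1cc(O)cc(O)c1 | target

**Step count:** 7 steps in total; longest linear sequence 6 steps (steps 1, 2, 3, 5, 6, 7).

**Steps most likely to fail**

Step 3 (Proposed new method). Proton loss or a hydride shift from the oxyallyl cation, or direct silane reduction of the benzylidene dione, may outrun electrocyclisation and hydride capture, and the ligand may not control the sense of conrotation well enough. The fallback uses known chemistry, sets out from 1 and comes back at 8. Claisen–Schmidt condensation of 1 with (E)-4-(trimethylsilyl)but-3-en-2-one (Ba(OH)2, EtOH) would give (1E,4E)-1-[3,5-bis(benzyloxy)phenyl]-5-(trimethylsilyl)penta-1,4-dien-3-one F1. An enantioselective silicon-directed Nazarov cyclisation (Zn(OTf)2, chiral spirocyclic phosphoric acid, PhOH as silyl acceptor) would close the same bond and give (R)-4-[3,5-bis(benzyloxy)phenyl]cyclopent-2-en-1-one F2. Conjugate addition of 3,4-(BnO)2C6H3MgBr with CuBr·SMe2 should occur anti to the existing aryl, and trapping the enolate with acetaldehyde would give (2S,3S,4R)-3-[3,4-bis(benzyloxy)phenyl]-4-[3,5-bis(benzyloxy)phenyl]-2-(1-hydroxyethyl)cyclopentan-1-one F3. Oxidation with Dess–Martin periodinane would return 8.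

Step 6. The bridged aldol addition may stall at the strongly enolised triketone or revert by retro-aldol before dehydration, or may close on the face syn to the 3,5-bis(benzyloxy)phenyl group. The fallback replaces the aldol by a Michael addition followed by dehydrogenation; it sets out from 8 and comes back at 13. Aldehyde 4 and Ph3P=CHCHO would give (2E)-3-[3,4-bis(benzyloxy)phenyl]prop-2-enal F4. The dianion of 8 (LiN(iPr)2) would add to it to give (2R,3S,4R)-3-[3,4-bis(benzyloxy)phenyl]-2-{(4E)-5-[3,4-bis(benzyloxy)phenyl]-3-hydroxypent-4-enoyl}-4-[3,5-bis(benzyloxy)phenyl]cyclopentan-1-one F5. Dehydration (TsOH cat.) would give (2R,3S,4R)-3-[3,4-bis(benzyloxy)phenyl]-2-{(2E,4E)-5-[3,4-bis(benzyloxy)phenyl]penta-2,4-dienoyl}-4-[3,5-bis(benzyloxy)phenyl]cyclopentan-1-one F6. DBU-mediated intramolecular Michael addition of the ring CH2 carbon to the β-carbon of the dienone (6-endo-trig, anti to the neighbouring aryl) would give (1R,5R,6S,7S)-7-[3,4-bis(benzyloxy)phenyl]-6-[3,5-bis(benzyloxy)phenyl]-4-{(E)-2-[3,4-bis(benzyloxy)phenyl]ethenyl}bicyclo[3.2.1]octane-2,8-dione F7. Aerobic dehydrogenation of the C2 ketone towards C3 (Pd(TFA)2 cat., DMSO, O2, AcOH) would then give 13.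

Step 7. Six-fold debenzylation may be incomplete, or the strained, non-enolisable dione and the electron-rich styryl dienone may degrade under the Lewis acid. The fallback reverses the order of deprotection and ring closure; it sets out from 11 and comes back at 14. Triketone 11, which carries no strained ring, would be debenzylated first (BCl3, C6HMe5, CH2Cl2, −78 °C) to (2R,3S,4R)-3-(3,4-dihydroxyphenyl)-2-[(4E)-5-(3,4-dihydroxyphenyl)-3-oxopent-4-enoyl]-4-(3,5-dihydroxyphenyl)cyclopentan-1-one F8. The acid-catalysed aldol condensation (TsOH cat., warm AcOH) would then be run on the free polyphenol to give 14 directly.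

**Further compounds**
F1 | step 3 | (1E,4E)-1-[3,5-bis(benzyloxy)phenyl]-5-(trimethylsilyl)penta-1,4-dien-3-one | C[Si](C)(C)/C=C/C(=O)/C=C/c1cc(OCc2ccccc2)cc(OCc2ccccc2)c1
F2 | step 3 | (R)-4-[3,5-bis(benzyloxy)phenyl]cyclopent-2-en-1-one | O=C1C=C[C@H](c2cc(OCc3ccccc3)cc(OCc3ccccc3)c2)C1
F3 | step 3 | (2S,3S,4R)-3-[3,4-bis(benzyloxy)phenyl]-4-[3,5-bis(benzyloxy)phenyl]-2-(1-hydroxyethyl)cyclopentan-1-one (carbinol epimers) | CC(O)[C@@H]1[C@@H](c2ccc(OCc3ccccc3)c(OCc3ccccc3)c2)[C@H](c2cc(OCc3ccccc3)cc(OCc3ccccc3)c2)CC1=O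
F4 | step 6 | (2E)-3-[3,4-bis(benzyloxy)phenyl]prop-2-enal | O=C/C=C/c1ccc(OCc2ccccc2)c(OCc2ccccc2)c1
F5 | step 6 | (2R,3S,4R)-3-[3,4-bis(benzyloxy)phenyl]-2-{(4E)-5-[3,4-bis(benzyloxy)phenyl]-3-hydroxypent-4-enoyl}-4-[3,5-bis(benzyloxy)phenyl]cyclopentan-1-one (carbinol epimers) | OC(/C=C/c1ccc(OCc2ccccc2)c(OCc2ccccc2)c1)CC(=O)[C@@H]1[C@@H](c2ccc(OCc3ccccc3)c(OCc3ccccc3)c2)[C@H](c2cc(OCc3ccccc3)cc(OCc3ccccc3)c2)CC1=O
F6 | step 6 | (2R,3S,4R)-3-[3,4-bis(benzyloxy)phenyl]-2-{(2E,4E)-5-[3,4-bis(benzyloxy)phenyl]penta-2,4-dienoyl}-4-[3,5-bis(benzyloxy)phenyl]cyclopentan-1-one | O=C(/C=C/C=C/c1ccc(OCc2ccccc2)c(OCc2ccccc2)c1)[C@@H]1[C@@H](c2ccc(OCc3ccccc3)c(OCc3ccccc3)c2)[C@H](c2cc(OCc3ccccc3)cc(OCc3ccccc3)c2)CC1=O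
F7 | step 6 | (1R,5R,6S,7S)-7-[3,4-bis(benzyloxy)phenyl]-6-[3,5-bis(benzyloxy)phenyl]-4-{(E)-2-[3,4-bis(benzyloxy)phenyl]ethenyl}bicyclo[3.2.1]octane-2,8-dione (either C4 epimer) | O=C1CC(/C=C/c2ccc(OCc3ccccc3)c(OCc3ccccc3)c2)[C@H]2C(=O)[C@@H]1[C@@H](c1ccc(OCc3ccccc3)c(OCc3ccccc3)c1)[C@@H]2c1cc(OCc2ccccc2)cc(OCc2ccccc2)c1
F8 | step 7 | (2R,3S,4R)-3-(3,4-dihydroxyphenyl)-2-[(4E)-5-(3,4-dihydroxyphenyl)-3-oxopent-4-enoyl]-4-(3,5-dihydroxyphenyl)cyclopentan-1-one | O=C(/C=C/c1ccc(O)c(O)c1)CC(=O)[C@@H]1[C@@H](c2ccc(O)c(O)c2)[C@H](c2cc(O)cc(O)c2)CC1=O
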